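**Retrosynthetic overview**
- The plan rests on one feature: the acyl part is an unbranched, saturated C26 chain whose only functional group is the ester at C1. C2 to C26 carry no handle, so an internal CH2–CH2 bond must be made from two alkyl fragments of like polarity.
- Key disconnection: C11–C12 is cut to a pentadecyl radical (palmitic acid minus CO2) and an 11-(benzyloxy)-11-oxoundecyl radical (monobenzyl dodecanedioate minus CO2). Forward, this is a crossed Kolbe electrolysis.
- Second disconnection: the ester C–O bond of the half-ester is cut to dodecanedioic acid and benzyl alcohol.
- No ring is formed at any stage; the only ring, the benzene ring, is bought in with benzyl alcohol.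

Key step: step 2

Remark: the target has no stereocentre and is achiral, so the call for a single enantiomer is met by the constitution alone.

**Route**

Step 1
Reactants: 1 dodecanedioic acid; 2 benzyl alcohol
Product: 3 12-(benzyloxy)-12-oxododecanoic acid (monobenzyl dodecanedioate)
Conditions: 1 (2 equiv), 2 (1 equiv), TsOH·H2O (5 mol%), toluene, reflux, Dean–Stark; cool, filter off recovered 1; SiO2
Reagents that add atoms: none
Why: Acid-catalysed Fischer esterification with azeotropic removal of water is reliable for a primary alcohol, and the twofold excess of diacid should bias the statistical mixture towards the half-ester, which is parted from recovered 1 (insoluble in cold toluene) and from the neutral dibenzyl diester by filtration and chromatography.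

Step 2
Reactants: 3 12-(benzyloxy)-12-oxododecanoic acid; 4 palmitic acid
Product: 5 benzyl hexacosanoate
Conditions: 3 (1 equiv), 4 (4 equiv), KOH (5 mol% of total acid), MeOH, Pt foil anode/Pt cathode, undivided cell, constant current ca. 0.25 A cm−2, 50–55 °C, polarity reversed periodically, stopped while the electrolyte is still weakly acidic; SiO2 (hexane, then hexane/EtOAc)
Reagents that add atoms: none
Why: Each carboxylate is discharged at the carboxylate-covered platinum anode by one-electron oxidation and loses CO2, and the pentadecyl and 11-(benzyloxy)-11-oxoundecyl radicals pair in the dense layer at the electrode, which joins C11 to C12, while the cathode reduces the acid protons to H2 and regenerates carboxylate. The closest known reaction type is the mixed Kolbe electrolysis of a fatty acid with a dicarboxylic acid half-ester, the classical anodic route to long-chain esters. No ring closes and no stereocentre is created. Coupling must win over further oxidation to the cation (Hofer–Moest path), which the two unstabilised primary radicals, the smooth Pt anode, the high current density and the weakly acidic methanol should secure. Hetero- against homocoupling is only statistical, so the fourfold excess of cheap 4 is used to make most radicals from 3 meet a pentadecyl radical, and only the carboxylate should be discharged because the benzyl ester has no ionisable group, its arene is not electron-rich and the free acid buffers the electrolyte against methoxide. The neutral products (triacontane, 5 and dibenzyl docosanedioate) differ strongly in polarity and should be parted on silica.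

**Compound list**
1 | dodecanedioic acid | OC(=O)CCCCCCCCCCC(=O)O | starting material
2 | benzyl alcohol | OCc1ccccc1 | starting material
3 | 12-(benzyloxy)-12-oxododecanoic acid (monobenzyl dodecanedioate) | OC(=O)CCCCCCCCCCC(=O)OCc1ccccc1 | intermediate
4 | palmitic acid (hexadecanoic acid) | CCCCCCCCCCCCCCCC(=O)O | starting material
5 | benzyl hexacosanoate | CCCCCCCCCCCCCCCCCCCCCCCCCC(=O)OCc1ccccc1 | target

**Step count**
Total steps: 2. Longest linear sequence: 2 steps (1 → 3 → 5).

**Steps most likely to fail**
The route has only two steps, so both are ranked, the riskier first.

1. Step 2 (crossed Kolbe electrolysis). Three processes could spoil it: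
- The radical pairing is statistical and could run largely to the two symmetrical dimers.
- The waxy neutral products could coat the anode and push the reaction to the two-electron cation path.
- The benzyl ester could exchange with methanol if the electrolyte turns basic, or be attacked at the anode.

Fallback: it sets out from 3 and comes back to the route at 5, and 4 is not used. It forms the same C11–C12 bond by a nickel-catalysed decarboxylative alkyl–alkyl cross-coupling, without electrode or methanol. The free acid of 3 would be turned into its redox-active ester 1-benzyl 12-(1,3-dioxoisoindolin-2-yl) dodecanedioate F1 (N-hydroxyphthalimide, N,N'-diisopropylcarbodiimide, cat. DMAP, CH2Cl2, rt). Purchased 1-bromopentadecane F2 would be converted with Mg in THF into pentadecylmagnesium bromide F3. Transmetallation with ZnCl2 (0.5 equiv) would give dipentadecylzinc F4. Coupling of F1 with F4 (NiCl2·glyme, 4,4'-di-tert-butyl-2,2'-bipyridine, THF/DMF, rt) should give 5 directly. The benzyl ester is expected to tolerate the organozinc reagent, and the coupling is not statistical.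

2. Step 1 (half-esterification). The esterification may not stop at the half-ester, and the mixture of diacid, half-ester and diester, all waxy long-chain compounds, may be tedious to separate.

Fallback: it sets out from 2 and comes back to the route at 3. The two chain ends are told apart by oxidation state instead of by statistics. Purchased 12-hydroxydodecanoic acid F5 would be esterified with an excess of 2 (TsOH, toluene, reflux, Dean–Stark) to benzyl 12-hydroxydodecanoate F6. The primary alcohol of F6 would then be oxidised to the acid (TEMPO cat., PhI(OAc)2, MeCN/H2O/CH2Cl2, rt), conditions that should leave the benzyl ester intact, to give 3.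

**Further compounds**
F1 | step 2 | 1-benzyl 12-(1,3-dioxoisoindolin-2-yl) dodecanedioate | O=C(CCCCCCCCCCC(=O)OCc1ccccc1)ON1C(=O)c2ccccc2C1=O
F2 | step 2 | 1-bromopentadecane (purchased) | CCCCCCCCCCCCCCCBr
F3 | step 2 | pentadecylmagnesium bromide | CCCCCCCCCCCCCCC[Mg]Br
F4 | step 2 | dipentadecylzinc | CCCCCCCCCCCCCCC[Zn]CCCCCCCCCCCCCCC
F5 | step 1 | 12-hydroxydodecanoic acid (purchased) | OCCCCCCCCCCCC(=O)O
F6 | step 1 | benzyl 12-hydroxydodecanoate | OCCCCCCCCCCCC(=O)OCc1ccccc1
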